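**Retrosynthetic overview**
1. Depside C(=O)–OAr bond: acid 7 (A ring, both phenols as benzyl ethers) plus phenol 15 (B ring, CO2H as benzyl ester); one final hydrogenolysis frees the two OH groups and the CO2H.
2. Each ArCH2–C(=O)C5H11 bond: lateral (benzylic) lithiation of a protected orsellinate plus the hexanoyl Weinreb amide 3.
3. A ring from methyl orsellinate 1 (bis-benzylation, acylation, saponification); B ring from orsellinic acid 8 (benzyl ester, 4-O-MOM, 2-O-Me, acylation, MOM removal).
4. No ring is constructed: both benzene rings are bought as orsellinates. Order: acid 7, phenol 15, esterification, global debenzylation.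

Assumption: the target has no stereocentre (it is achiral), so "single enantiomer" needs no stereocontrol; N-methoxy-N-methylhexanamide 3 is taken as a catalogue compound.

**Route**

Step 1
Reactants: 1 methyl 2,4-dihydroxy-6-methylbenzoate (methyl orsellinate)
Product: 2 methyl 2,4-bis(benzyloxy)-6-methylbenzoate
Conditions: BnBr (2.5 equiv), K2CO3, DMF, 60 °C
Reagents that add atoms: benzyl bromide, BrCc1ccccc1
Why: Williamson ether synthesis; excess BnBr in warm DMF benzylates both phenols, including the hydrogen-bonded 2-OH, and leaves the methyl ester untouched.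

Step 2
Reactants: 2 methyl 2,4-bis(benzyloxy)-6-methylbenzoate; 3 N-methoxy-N-methylhexanamide
Product: 6 methyl 2,4-bis(benzyloxy)-6-(2-oxoheptyl)benzoate, via benzylic lithium species 4 (not isolated), via lithium tetrahedral adduct 5 (not isolated)
Conditions: LDA (1.2 equiv), THF, −78 °C; then 3, −78 → −40 °C; 1 M HCl quench
Reagents that add atoms: none
Why: Lateral lithiation of the o-toluate gives an ester-stabilised benzylic anion, and its Weinreb amide acylation stops at the chelated tetrahedral adduct, so the ketone appears only on quench and is not over-added; no stereocentre is formed.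

Step 3
Reactants: 6 methyl 2,4-bis(benzyloxy)-6-(2-oxoheptyl)benzoate
Product: 7 2,4-bis(benzyloxy)-6-(2-oxoheptyl)benzoic acid
Conditions: KOH, DMSO/H2O, 80 °C; then cold 1 M HCl to pH 3
Reagents that add atoms: potassium hydroxide, [K+].[OH-]
Why: Saponification (BAc2) with excess hydroxide in a dipolar solvent overcomes the di-ortho hindrance; benzyl ethers are inert to base, and cold, mild acidification returns the open keto acid.

Step 4
Reactants: 8 2,4-dihydroxy-6-methylbenzoic acid (orsellinic acid)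
Product: 9 benzyl 2,4-dihydroxy-6-methylbenzoate
Conditions: BnBr (1.05 equiv), KHCO3, DMF, rt
Reagents that add atoms: benzyl bromide, BrCc1ccccc1
Why: Chemoselective carboxyl O-alkylation; bicarbonate ionises only the carboxylic acid and not the phenols, and room temperature avoids decarboxylation of orsellinic acid.

Step 5
Reactants: 9 benzyl 2,4-dihydroxy-6-methylbenzoate
Product: 10 benzyl 2-hydroxy-4-(methoxymethoxy)-6-methylbenzoate
Conditions: MOMCl (1.1 equiv), i-Pr2NEt, CH2Cl2, 0 °C
Reagents that add atoms: chloromethyl methyl ether, COCCl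
Why: Regioselective O-alkylation (MOM protection); the 2-OH is tied up in a hydrogen bond to the ester carbonyl, so one equivalent of MOMCl takes the freer, more acidic 4-OH.

Step 6
Reactants: 10 benzyl 2-hydroxy-4-(methoxymethoxy)-6-methylbenzoate
Product: 11 benzyl 2-methoxy-4-(methoxymethoxy)-6-methylbenzoate
Conditions: MeI (3 equiv), K2CO3, DMF, 40 °C
Reagents that add atoms: iodomethane, CI
Why: Williamson methylation of the remaining chelated phenol; the MOM acetal and the benzyl ester are stable to K2CO3/MeI.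

Step 7
Reactants: 11 benzyl 2-methoxy-4-(methoxymethoxy)-6-methylbenzoate; 3 N-methoxy-N-methylhexanamide
Product: 14 benzyl 2-methoxy-4-(methoxymethoxy)-6-(2-oxoheptyl)benzoate, via benzylic lithium species 12 (not isolated), via lithium tetrahedral adduct 13 (not isolated)
Conditions: LDA (1.2 equiv), THF, −78 °C; then 3, −78 → −40 °C; 1 M HCl quench at −78 °C
Reagents that add atoms: none
Why: Same lateral lithiation/Weinreb acylation as step 2; the toluate CH3 is far more acidic than the ester OCH2Ph or the MOM CH2, and LDA at −78 °C does not ortho-metalate; no stereocentre is formed.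

Step 8
Reactants: 14 benzyl 2-methoxy-4-(methoxymethoxy)-6-(2-oxoheptyl)benzoate
Product: 15 benzyl 4-hydroxy-2-methoxy-6-(2-oxoheptyl)benzoate
Conditions: conc. HCl (cat.), MeOH, 40 °C
Reagents that add atoms: none
Why: Acid-catalysed acetal exchange (MOM cleavage) transfers the CH2OMe unit to methanol; the hindered benzyl ester, the aryl methyl ether and the ketone survive dilute methanolic acid.

Step 9
Reactants: 7 2,4-bis(benzyloxy)-6-(2-oxoheptyl)benzoic acid; 15 benzyl 4-hydroxy-2-methoxy-6-(2-oxoheptyl)benzoate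
Product: 17 benzyl 4-{[2,4-bis(benzyloxy)-6-(2-oxoheptyl)benzoyl]oxy}-2-methoxy-6-(2-oxoheptyl)benzoate, via O-acylisourea 16 (not isolated)
Conditions: DCC (1.2 equiv), DMAP (0.2 equiv), CH2Cl2, 0 °C → rt
Reagents that add atoms: none
Why: Steglich esterification; DCC activates the hindered acid and DMAP relays the acyl group to the acidic para-carboalkoxy phenol, while ketones, benzyl ethers and the benzyl ester are spectators.

Step 10
Reactants: 17 benzyl 4-{[2,4-bis(benzyloxy)-6-(2-oxoheptyl)benzoyl]oxy}-2-methoxy-6-(2-oxoheptyl)benzoate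
Product: 18 arthonioic acid
Conditions: H2 (1 atm), 10% Pd/C, EtOAc, rt
Reagents that add atoms: none
Why: Catalytic hydrogenolysis removes the two benzyl ethers and the benzyl ester in one operation; the depside aryl ester, the aryl methyl ether and the non-conjugated ketones are not reduced under these conditions.

**Compound list**
1 | methyl 2,4-dihydroxy-6-methylbenzoate (methyl orsellinate) | COC(=O)c1c(C)cc(O)cc1O | starting material
2 | methyl 2,4-bis(benzyloxy)-6-methylbenzoate | COC(=O)c1c(C)cc(OCc2ccccc2)cc1OCc1ccccc1 | intermediate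
3 | N-methoxy-N-methylhexanamide | CCCCCC(=O)N(C)OC | starting material
4 | methyl 2,4-bis(benzyloxy)-6-(lithiomethyl)benzoate | [Li]Cc1cc(OCc2ccccc2)cc(OCc2ccccc2)c1C(=O)OC | intermediate (not isolated)
5 | lithium tetrahedral adduct of 4 and 3 | CCCCCC(O[Li])(N(C)OC)Cc1cc(OCc2ccccc2)cc(OCc2ccccc2)c1C(=O)OC | intermediate (not isolated)
6 | methyl 2,4-bis(benzyloxy)-6-(2-oxoheptyl)benzoate | CCCCCC(=O)Cc1cc(OCc2ccccc2)cc(OCc2ccccc2)c1C(=O)OC | intermediate
7 | 2,4-bis(benzyloxy)-6-(2-oxoheptyl)benzoic acid | CCCCCC(=O)Cc1cc(OCc2ccccc2)cc(OCc2ccccc2)c1C(=O)O | intermediate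
8 | 2,4-dihydroxy-6-methylbenzoic acid (orsellinic acid) | Cc1cc(O)cc(O)c1C(=O)O | starting material
9 | benzyl 2,4-dihydroxy-6-methylbenzoate | Cc1cc(O)cc(O)c1C(=O)OCc1ccccc1 | intermediate
10 | benzyl 2-hydroxy-4-(methoxymethoxy)-6-methylbenzoate | COCOc1cc(C)c(C(=O)OCc2ccccc2)c(O)c1 | intermediate
11 | benzyl 2-methoxy-4-(methoxymethoxy)-6-methylbenzoate | COCOc1cc(C)c(C(=O)OCc2ccccc2)c(OC)c1 | intermediate
12 | benzyl 2-(lithiomethyl)-6-methoxy-4-(methoxymethoxy)benzoate | [Li]Cc1cc(OCOC)cc(OC)c1C(=O)OCc1ccccc1 | intermediate (not isolated)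
13 | lithium tetrahedral adduct of 12 and 3 | CCCCCC(O[Li])(N(C)OC)Cc1cc(OCOC)cc(OC)c1C(=O)OCc1ccccc1 | intermediate (not isolated)
14 | benzyl 2-methoxy-4-(methoxymethoxy)-6-(2-oxoheptyl)benzoate | CCCCCC(=O)Cc1cc(OCOC)cc(OC)c1C(=O)OCc1ccccc1 | intermediate
15 | benzyl 4-hydroxy-2-methoxy-6-(2-oxoheptyl)benzoate | CCCCCC(=O)Cc1cc(O)cc(OC)c1C(=O)OCc1ccccc1 | intermediate
16 | O-acylisourea of acid 7 with DCC | CCCCCC(=O)Cc1cc(OCc2ccccc2)cc(OCc2ccccc2)c1C(=O)OC(=NC1CCCCC1)NC1CCCCC1 | intermediate (not isolated)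
17 | benzyl 4-{[2,4-bis(benzyloxy)-6-(2-oxoheptyl)benzoyl]oxy}-2-methoxy-6-(2-oxoheptyl)benzoate | CCCCCC(=O)Cc1cc(OCc2ccccc2)cc(OCc2ccccc2)c1C(=O)Oc1cc(CC(=O)CCCCC)c(C(=O)OCc2ccccc2)c(OC)c1 | intermediate
18 | arthonioic acid, 4-{[2,4-dihydroxy-6-(2-oxoheptyl)benzoyl]oxy}-2-methoxy-6-(2-oxoheptyl)benzoic acid | CCCCCC(=O)Cc1cc(O)cc(O)c1C(=O)Oc1cc(CC(=O)CCCCC)c(C(=O)O)c(OC)c1 | target

**Totals**
Total step count: 10 (3 to acid 7, 5 to phenol 15, coupling, hydrogenolysis).
Longest linear sequence: 7 steps (8 → 9 → 10 → 11 → 14 → 15 → 17 → 18, steps 4–10).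

**Three steps most likely to fail, each with a fallback**

Step 9 (coupling). The activated o-(2-oxoalkyl)benzoic acid is di-ortho hindered and can close onto its own ketone enol instead of acylating 15. The fallback masks that ketone and sets out from 6. Ketalisation with 1,2-bis(trimethylsilyloxy)ethane and catalytic TMSOTf in CH2Cl2 at −78 °C gives methyl 2,4-bis(benzyloxy)-6-[(2-pentyl-1,3-dioxolan-2-yl)methyl]benzoate F1. Saponification (KOH, aqueous DMSO, 100 °C, then acidification to pH 4–5 in the cold) gives 2,4-bis(benzyloxy)-6-[(2-pentyl-1,3-dioxolan-2-yl)methyl]benzoic acid F2, which has no enolisable ketone next to the carboxyl. DCC/DMAP coupling with 15 passes through the O-acylisourea of the ketal acid F3 and gives the dioxolane-protected depside benzyl ester F4. Brief treatment with 1 M HCl in THF at room temperature removes the dioxolane, and the sequence comes back to the route at 17.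

Step 7 (lateral acylation of a benzyl ester). The benzyl ester may suffer attack, OCH2Ph deprotonation or self-condensation under LDA. The fallback sets out from 11 and does the C–C bond formation on a carboxylate that cannot act as an electrophile. Hydrogenolysis (H2, Pd/C, EtOAc) gives 2-methoxy-4-(methoxymethoxy)-6-methylbenzoic acid F5. LDA (2.3 equiv, THF, −78 → −20 °C) gives the dilithio carboxylate/benzylic dianion F6, which adds to 3 at −78 °C to give the dilithium tetrahedral adduct F7. A cold pH 4 quench releases 2-methoxy-4-(methoxymethoxy)-6-(2-oxoheptyl)benzoic acid F8. Carboxyl-selective benzylation (BnBr, KHCO3, DMF, rt) then comes back to the route at 14.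

Step 3 (saponification of the hindered keto ester). Hot base may be slow on the di-ortho-substituted ester, and the neighbouring ketone enolates can divert material by intramolecular acylation. The fallback sets out from 2 and hydrolyses before the ketone exists. KOH in aqueous DMSO at 100 °C gives 2,4-bis(benzyloxy)-6-methylbenzoic acid F9. LDA (2.3 equiv, THF, −78 → −20 °C) gives the dilithio dianion F10, which is acylated by 3 through the dilithium tetrahedral adduct F11. A cold dilute-acid quench delivers the keto acid directly, coming back to the route at 7.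

**Further compounds**
F1 | step 9 | methyl 2,4-bis(benzyloxy)-6-[(2-pentyl-1,3-dioxolan-2-yl)methyl]benzoate | CCCCCC1(Cc2cc(OCc3ccccc3)cc(OCc3ccccc3)c2C(=O)OC)OCCO1
F2 | step 9 | 2,4-bis(benzyloxy)-6-[(2-pentyl-1,3-dioxolan-2-yl)methyl]benzoic acid | CCCCCC1(Cc2cc(OCc3ccccc3)cc(OCc3ccccc3)c2C(=O)O)OCCO1
F3 | step 9 | O-acylisourea of the ketal acid F2 with DCC | CCCCCC1(Cc2cc(OCc3ccccc3)cc(OCc3ccccc3)c2C(=O)OC(=NC2CCCCC2)NC2CCCCC2)OCCO1
F4 | step 9 | benzyl 4-{[2,4-bis(benzyloxy)-6-[(2-pentyl-1,3-dioxolan-2-yl)methyl]benzoyl]oxy}-2-methoxy-6-(2-oxoheptyl)benzoate | CCCCCC1(Cc2cc(OCc3ccccc3)cc(OCc3ccccc3)c2C(=O)Oc2cc(CC(=O)CCCCC)c(C(=O)OCc3ccccc3)c(OC)c2)OCCO1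
F5 | step 7 | 2-methoxy-4-(methoxymethoxy)-6-methylbenzoic acid | COCOc1cc(C)c(C(=O)O)c(OC)c1
F6 | step 7 | lithium 2-(lithiomethyl)-6-methoxy-4-(methoxymethoxy)benzoate | [Li]Cc1cc(OCOC)cc(OC)c1C(=O)O[Li]
F7 | step 7 | dilithium tetrahedral adduct of F6 and 3 | CCCCCC(O[Li])(N(C)OC)Cc1cc(OCOC)cc(OC)c1C(=O)O[Li]
F8 | step 7 | 2-methoxy-4-(methoxymethoxy)-6-(2-oxoheptyl)benzoic acid | CCCCCC(=O)Cc1cc(OCOC)cc(OC)c1C(=O)O
F9 | step 3 | 2,4-bis(benzyloxy)-6-methylbenzoic acid | Cc1cc(OCc2ccccc2)cc(OCc2ccccc2)c1C(=O)O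
F10 | step 3 | lithium 2,4-bis(benzyloxy)-6-(lithiomethyl)benzoate | [Li]Cc1cc(OCc2ccccc2)cc(OCc2ccccc2)c1C(=O)O[Li]
F11 | step 3 | dilithium tetrahedral adduct of F10 and 3 | CCCCCC(O[Li])(N(C)OC)Cc1cc(OCc2ccccc2)cc(OCc2ccccc2)c1C(=O)O[Li]
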